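Percent of the starting material charged is the unit I keep, since in it the midnight run at 2 mM and the autumn run at 1.3 mM can be added and subtracted as one account.

| setting | midnight | autumn | flask |
|---|---|---|---|
| starting material | 2 mM | 1.3 mM | 2.0 mM |
| first nucleophile | 1 equiv | 1 equiv | 1.00 equiv |
| second nucleophile | 3 equiv | 3 equiv | 3.00 equiv |
| remark | the very flask that is asked about, followed so far | run made earlier |  |
| time |  |  | 10 min |

midnight run (percent of the starting material charged)

| time / s | target / % | other capture product / % | starting material / % |
|---|---|---|---|
| 10.0 | 24.1 | 16.9 | 0 |
| 20.0 | 15.0 | 16.8 | 0 |
| 40.0 | 12.4 | 17.1 | 0.3 |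
| 80.0 | 11.8 | 16.9 | 0 |

autumn run (percent of the starting material charged)

| time / min | target / % | other capture product / % | starting material / % |
|---|---|---|---|
| 0.333 | 13.3 | 17.3 | 0 |
| 0.667 | 12.5 | 17.7 | 0.1 |
| 1.00 | 12.2 | 15.7 | 0.8 |
| 2.00 | 11.5 | 17.0 | 0.4 |
| 4.00 | 12.7 | 17.1 | 0 |

(scatter of a reading: 0.5 percentage points)

- share of target in target plus other capture product at 0.25 s
- share of target in target plus other capture product at 12 s
- share of target in target plus other capture product at 10 min

1. In the autumn run the starting material reads 0 % at 4.00 min, the other capture product averages 17.0 %, and target levels at 12.2 %, so 70.8 % stands in no column. In the midnight run target falls from 24.1 % to 11.8 % while the other capture product stays flat, so I take that unseen rest to have come out of target.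

2. What the other capture product did not take is 83.0 %, and 12.2 % of it gives 0.147, which I call the plateau fraction φ, target at the plateau over everything the other capture product did not take.

3. For 10 min I have two ways: the last midnight reading gives a share of 41.1 %, and the autumn averages, from a different concentration, give 41.9 %. They differ by 0.80 percentage points, which the scatter allows, so I trust about 41.9 %.

4. For 12 s I interpolate the midnight excess over the plateau geometrically, which gives c(target) of 21.1 % and a share of 55.4 %.

5. At 0.25 s, far earlier than the first reading at 10.0 s, I have no reading, so I set down the whole-run balance, 83.0 %, as a rough stand-in for the share, knowing that it counts the whole capture and is not a share of that moment.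

6. The forecast gives 77 %, 55 % and 41.7 %, and says of the first: “This is uncertain because the mechanism is unknown”.

7. The flask gives 89.3 %, 54.5 % and 41.6 %, so at 0.25 s my stand-in lies closer to the flask than the forecast does, though still below it.

    starting material → intermediate (k = 1.60 s⁻¹)
    first nucleophile + intermediate → target (k = 90000 L mol⁻¹ s⁻¹)
    second nucleophile + intermediate → other capture product (k = 3000 L mol⁻¹ s⁻¹)
    target ⇌ isomer of the product (K = 5.80, k = 0.160 s⁻¹)

Striking the turning of target into isomer of the product out of the flask lifts the share at 10 min from 41.6 % to 82.9 %, so the unseen rest is that isomer, 70.7 % in the flask. With other capture product at 17.1 %, φ gives the flask 12.2 % of target, and it holds 12.2 %. In the neighbour flask with 0.250 equiv of first nucleophile the other capture product stands at 75.0 %, so φ gives 3.67 % of target, and that flask holds 3.68 %.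

(Readings and results were generated by integration for an exercise, noise included.)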